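Atom numbering (eremophilane numbering, used for the target and all bicyclic intermediates): ring A = C1, C2, C3, C4, C5, C10; ring B = C5, C6, C7, C8, C9, C10; C11 = carbinol carbon on C7; C14 = the carbon on C5; C15 = the methyl on C4. Compound numbers are those of the steps and of the compound list.

## Analysis of the target

Target 31 is an eremophilane: two fused six-membered carbocycles, ring A (C1–C5, C10) and ring B (C5–C10), sharing the C5–C10 bond. Ring B is a cross-conjugated 6,9-dien-8-one whose C7 carries a tertiary carbinol (C11). Ring A carries three contiguous stereocentres: C3 (R, acyloxy), C4 (R, methyl) and the quaternary C5 (R, methyl C14). The C4 and C5 methyl groups are cis to each other, and the C3 oxygen is trans to the C4 methyl, so it is equatorial on the ring A chair in which C14 is axial. The acyl group is (Z)-2-methyl-3-(methylsulfanyl)prop-2-enoate; its sulfide is oxidised by peroxides and singlet oxygen, and its Z geometry can be lost by reversible conjugate addition. The tertiary allylic C11 alcohol dehydrates under acid, and the dienone is sensitive to nucleophiles and strong base. The hard parts are the quaternary C5 next to C4 with a defined cis relationship, and the late oxidation pattern of ring B, which must be built without touching the ester. The strategy rests on one feature: C5 carries a methyl and its neighbour C10 is the β-carbon of the C8 enone. A C5–C10–C14 cyclopropane β to a C8 carbonyl is therefore a masked angular methyl plus the C9=C10 alkene, and C5=C10 with oxygen at C8 is exactly what dearomatisation of a 6-methoxytetralin delivers.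

## Retrosynthetic reasoning

Target 31 is first cut at the C3–O bond of the ester, giving diol 21 and acid 30. The cut is made with inversion at C3 for two reasons. The vinyl sulfide of 30 would not survive the oxidation that completes ring B, so it must arrive last. The hydroxyl that steers the key step must be cis to the C4 methyl, whereas the ester oxygen is trans. The forward Mitsunobu esterification has to join the hindered secondary alcohol of 21 to 30 with clean inversion and leave the tertiary C11 alcohol alone.

Diol 21 is traced to isopropylidene dienone 18 by removing the C11–O bond and moving C6=C7 back to C7=C11. In the forward sense an ene reaction with singlet oxygen (from 19) does both jobs at once through hydroperoxide 20. It is preferred to a separate dehydrogenation because the exocyclic s-cis enone of 18 is the only alkene that can react.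

Dienone 18 is cut at C7–C11 to hydroxy enone 14 and acetone 15. Forward, the kinetic C7 dienolate 16 adds to 15 to give aldol 17, which is dehydrated. This brings in all three side-chain carbons at the only kinetically acidic carbon of 14.

Enone 14 is the pivotal simplification. C14 is reconnected to C10 and the C8 carbonyl is masked, which leads through cyclopropyl ketone 13 to cyclopropane 12. Forward, acid must remove the dioxolane and open the C10–C14 bond by homoconjugation, so that C14 stays on C5 as the methyl and C9=C10 appears in conjugation. The gain is that the quaternary centre never has to be made by C–C bond formation at a congested sp3 carbon.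

Cyclopropane 12 is cut at C5–C14 and C10–C14 to homoallylic alcohol 9 and diiodomethane 10. Both bonds form in one [2+1] addition, and the face is chosen by the C3 hydroxyl through zinc alkoxide 11. A cut at C4–C5 or C5–C6 would leave the quaternary centre to an alkylation with no handle for face control.

Ketal 9 comes from enol ether 7 and ethane-1,2-diol 8 by acetal exchange, and 7 from tetralol 6 by Birch reduction. The dearomatisation places the tetrasubstituted alkene at C5=C10 and the oxygen at C8, so both rings and the correct oxidation pattern are bought with the aromatic starting material.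

Tetralol 6 holds the only two stereocentres set by reagent control, C3 and C4. They go back to racemic ketone 5, in which C4 is benzylic and α to the carbonyl and therefore configurationally labile. An asymmetric transfer hydrogenation can thus funnel both enantiomers into one cis alcohol. Ketone 5 is the C-methylation product of tetralone 1 and iodomethane 2, reached through enamine 3 and iminium salt 4.

Acid 30 is cut at the C–S bond to iodo acid 28 and sodium methanethiolate 29, a vinylic substitution with retention. Acid 28 arises by oxidation of alcohol 26 through enal 27. Alcohol 26 comes from prop-2-yn-1-ol 22, methylmagnesium bromide 23 and iodine 24 through the chelated vinylmagnesium 25, which fixes the Z geometry.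

## Alternatives that were turned down

Alternative 1: Here ring B is cut at C5–C10 and C8–C9 in a retro-Diels–Alder sense. Because C5–C10 also belongs to ring A, both rings open to a chain with a C5=C6–C7=C8 diene, a C9≡C10 alkyne and the C1–C4 tether between them. On heating, the intramolecular cycloaddition would give A1, the 3,11-bis-silyl ether of eremophila-6,9-diene.
- For it: both rings and the quaternary C5 form in one step. The C11 oxygen and C6=C7 are already in place. C3 can be carried in its final R configuration, so no inversion and no ene oxidation are needed. On functional-group placement this route is stronger than the chosen one.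
- Against it: the diene terminus C5 bears both a methyl and the tether, so one of them must point inward in the s-cis diene, and the alkyne is unactivated, so a high temperature is to be expected. The configuration at C5 would rest on 1,2-induction from C4 across a flexible tether. C3 and C4 must be set by acyclic stereocontrol over several steps. A1 still needs oxidation of the doubly allylic C8 next to a tertiary allylic silyl ether.
- In its place the chosen route offers both rings from a commercial tetralone and a C5 configuration enforced by delivery from a bound oxygen.

Alternative 2: Here ring A is cut at C1–C10 and C3 is reconnected to C8, which leads back to a 2-vinylbicyclo[2.2.2]octenol cage of anisole origin. The potassium alkoxide would undergo an anionic oxy-Cope shift to A2, the cis-fused 8-methoxy-4,5-dimethyloctal-8-en-3-one.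
- For it: the [3,3] shift of such alkoxides is fast and dependable, probably more so than the directed cyclopropanation, and the rigid cage fixes the C4/C5 relationship.
- Against it: A2 has C10 as an sp3 CH and C3 as a ketone. After enol ether hydrolysis a dione with three enolisable flanks must be dehydrogenated selectively at C9–C10. C4 becomes epimerisable. Hydride reduction at C3 is expected to avoid the axial C5 methyl and give the axial alcohol, so an inversion is needed anyway. The cage comes from a Diels–Alder reaction that is racemic unless made asymmetric.
- In its place the chosen route releases the enone in the correct oxidation state in the ring-opening step and takes its absolute configuration from one catalytic reduction.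

Alternative 3: Here the C5–C10 bond is seen as the result of a transannular carbonyl-ene reaction in a ten-membered ketone, which itself comes from an oxy-Cope ring expansion (C7–C8 formed, C5–C10 broken) of a ring A cyclohexanol with a vinyl group on C10 and an alkenyl group on C5. Heating would give A3, the trans-fused 10-hydroxyeremophil-6-ene 3,11-bis-silyl ether.
- For it: a single thermal operation builds ring B and delivers C6=C7 and the C11 oxygen where the target has them. On this point it is stronger than the chosen route, which spends three steps there.
- Against it: the substrate must already contain a quaternary C5, which the rearrangement erases and the ene step has to rebuild under control of a medium-ring conformation. The neutral oxy-Cope step needs a high temperature. A3 still requires dehydration of the C10 alcohol towards C9 rather than C1, and oxidation of C8.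
- In its place the chosen route has a much shorter path to the key substrate and creates C5 only once, from a defined face.

Key step: step 5

Remark on the chemistry (assumption): the (S,S)-TsDPEN ruthenium complex is assumed to give the (2S) carbinol of 6; if the sense of induction proves opposite, the (R,R) complex is used and nothing else changes.

Step 1
Reactants: 1 6-methoxy-3,4-dihydronaphthalen-2(1H)-one (6-methoxy-2-tetralone); 2 iodomethane
Product: 5 rac-6-methoxy-1-methyl-3,4-dihydronaphthalen-2(1H)-one, via pyrrolidine enamine 3 (not isolated), via C1-methyl iminium iodide 4 (not isolated)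
Conditions: pyrrolidine (1.3 equiv), PhMe, reflux, Dean–Stark, N2; evaporate; MeI (3 equiv), MeCN, 60 °C; then H2O, 60 °C
Reagents that add atoms: iodomethane (CI); water (O)
Why: Stork enamine alkylation: the enamine forms towards C1 (conjugated with the arene), is C-methylated once, and hydrolysis returns the ketone, which avoids the double alkylation of direct enolate methylation. The new centre is racemic and labile, which step 2 exploits.

Step 2
Reactants: 5 rac-6-methoxy-1-methyl-3,4-dihydronaphthalen-2(1H)-one
Product: 6 (1R,2S)-6-methoxy-1-methyl-1,2,3,4-tetrahydronaphthalen-2-ol (cis)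
Conditions: RuCl(p-cymene)[(S,S)-TsDPEN] (1 mol %), HCO2H/Et3N (5:2), DMF, 35 °C
Reagents that add atoms: none
Why: Noyori–Ikariya asymmetric transfer hydrogenation under dynamic kinetic resolution: the benzylic α-keto C–H epimerises quickly in the amine medium while the catalyst reduces one enantiomer faster. Hydride is delivered anti to the pseudo-axial methyl, which sets the cis relationship, and the catalyst sets the absolute configuration at both centres (C3 and C4 of the target).

Step 3
Reactants: 6 (1R,2S)-6-methoxy-1-methyl-1,2,3,4-tetrahydronaphthalen-2-ol
Product: 7 (1R,2S)-6-methoxy-1-methyl-1,2,3,4,5,8-hexahydronaphthalen-2-ol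
Conditions: Li (8 equiv), NH3(l)/THF, t-BuOH (5 equiv), −78 → −33 °C; then MeOH, NH4Cl
Reagents that add atoms: none
Why: Birch reduction of the anisole ring: protonation ortho and meta to the methoxy group leaves the enol ether at C7=C8 and the tetrasubstituted alkene at C5=C10. The lithium alkoxide at C3 and both stereocentres are untouched.

Step 4
Reactants: 7 (1R,2S)-6-methoxy-1-methyl-1,2,3,4,5,8-hexahydronaphthalen-2-ol; 8 ethane-1,2-diol
Product: 9 (3S,4R)-3-hydroxy-4-methyloctal-5(10)-en-8-one ethylene ketal (hydroxyl cis to the C4 methyl)
Conditions: HOCH2CH2OH (10 equiv), p-TsOH·H2O (2 mol %), THF, 0 °C → rt; Et3N quench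
Reagents that add atoms: ethane-1,2-diol (OCCO)
Why: Acetal exchange: C-protonation of the enol ether gives an oxocarbenium ion at C8 that the diol traps, and loss of methanol closes the dioxolane. No free ketone is formed, so the alkene has no path into conjugation and stays at C5=C10, as in ketalisations of 5(10)-unsaturated 19-norsteroids.

Step 5
Reactants: 9 (3S,4R)-3-hydroxy-4-methyloctal-5(10)-en-8-one ethylene ketal; 10 diiodomethane
Product: 12 (3S,4R,5S,10S)-3-hydroxy-4-methyl-5,10-methylenedecalin-8-one ethylene ketal (C14 on the face of the C3 hydroxyl), via ethylzinc alkoxide 11 (not isolated)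
Conditions: Et2Zn (1.1 equiv), CH2Cl2, 0 °C; then Et2Zn (4 equiv), CH2I2 (8 equiv), 0 °C → rt; sat. aq NH4Cl
Reagents that add atoms: diiodomethane (ICI)
Why: Et2Zn first turns the C3 hydroxyl into zinc alkoxide 11, and exchange with CH2I2 places an (iodomethyl)zinc unit on that oxygen. Methylene is then transferred to C5=C10 through a concerted butterfly transition state (Simmons–Smith reaction, Furukawa modification), the closest known case being the hydroxyl-directed cyclopropanation of 5(10)-unsaturated 19-norsteroid 3-alcohols. The three-membered ring closes by a single [2+1] addition in which C5–C14 and C10–C14 form together. The two new quaternary stereocentres C5 and C10 are both controlled by the C3 carbinol centre, because zinc held on an axial C3 oxygen can reach only the alkene face on which it sits. In that reactive half-chair the cis C4 methyl is pseudo-equatorial, close to the alkene plane, and does not shield the face; the conformer with a pseudo-axial methyl has an equatorial oxygen that cannot deliver. The step needs facial selectivity only, since C5=C10 is the sole alkene and is electron-rich enough for the electrophilic carbenoid, while undirected attack on so hindered an alkene is slow. The dioxolane has one oxygen towards each face and binds zinc far more weakly than the alkoxide, so it adds no net bias, and the buffered quench keeps it intact.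

Step 6
Reactants: 12 (3S,4R,5S,10S)-3-hydroxy-4-methyl-5,10-methylenedecalin-8-one ethylene ketal
Product: 14 (3S,4R,5R)-3-hydroxy-4,5-dimethyloctal-9-en-8-one, via cyclopropyl ketone 13 (not isolated)
Conditions: 3 M aq HCl, THF, rt, then 60 °C
Reagents that add atoms: water (O)
Why: Aqueous acid first hydrolyses the dioxolane to ketone 13; its enol towards C9 then pushes into the C10–C14 bond while C14 is protonated, a homoconjugate ring opening known from 5,10-methylene 3-keto steroids. Only C10 is β to the carbonyl, so C14 remains on C5 as the methyl, cis to the C4 methyl, and C9=C10 appears in conjugation.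

Step 7
Reactants: 14 (3S,4R,5R)-3-hydroxy-4,5-dimethyloctal-9-en-8-one; 15 acetone
Product: 17 (3S,4R,5R,7S)-3-hydroxy-7-(2-hydroxypropan-2-yl)-4,5-dimethyloctal-9-en-8-one, via dilithium alkoxide dienolate 16 (not isolated)
Conditions: LiN(i-Pr)2 (2.3 equiv), THF, −78 °C; acetone (3 equiv), −78 °C; aq NH4Cl at −78 °C
Reagents that add atoms: acetone (CC(C)=O)
Why: After the hydroxyl is deprotonated, kinetic α′-deprotonation of the enone gives the cross-conjugated C7 dienolate, which undergoes aldol addition to acetone. The side chain should enter trans to the axial C5 methyl, but C7 becomes trigonal in step 8, so its configuration is of no consequence.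

Step 8
Reactants: 17 (3S,4R,5R,7S)-3-hydroxy-7-(2-hydroxypropan-2-yl)-4,5-dimethyloctal-9-en-8-one
Product: 18 (3S,4R,5R)-3-hydroxyeremophila-7(11),9-dien-8-one
Conditions: p-TsOH·H2O (10 mol %), PhH, 70 °C, Dean–Stark
Reagents that add atoms: none
Why: Acid-catalysed dehydration of the tertiary β-hydroxy ketone. Under these equilibrating conditions the conjugated tetrasubstituted isopropylidene isomer is favoured over the isopropenyl isomer, and the secondary C3 alcohol does not ionise.

Step 9
Reactants: 18 (3S,4R,5R)-3-hydroxyeremophila-7(11),9-dien-8-one; 19 dioxygen
Product: 21 (3S,4R,5R)-3,11-dihydroxyeremophila-6,9-dien-8-one, via C11 hydroperoxide 20 (not isolated)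
Conditions: O2, tetraphenylporphyrin (1 mol %), visible light, CH2Cl2, 0 °C; then PPh3 (1.2 equiv), 0 °C → rt
Reagents that add atoms: dioxygen (O=O)
Why: Schenck ene reaction of singlet oxygen with an s-cis alkylidene ketone: oxygen bonds to the β-carbon C11 and the hydrogen is taken from C6, the group geminal to the carbonyl, which moves the alkene to C6=C7. The endocyclic s-trans C9=C10 enone is inert, and PPh3 reduces the hydroperoxide to the alcohol.

Step 10
Reactants: 22 prop-2-yn-1-ol; 23 methylmagnesium bromide; 24 iodine
Product: 26 (Z)-3-iodo-2-methylprop-2-en-1-ol, via vinylmagnesium alkoxide 25 (not isolated)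
Conditions: MeMgBr (3 equiv), CuI (10 mol %), THF, −10 °C → rt; then I2 (1.5 equiv), −78 → 0 °C; aq NH4Cl
Reagents that add atoms: methylmagnesium bromide (C[Mg]Br); iodine ([I][I])
Why: Copper-catalysed anti carbomagnesiation of the propargylic alkoxide puts the methyl on C2 and magnesium on C3, held cis to the CH2O group by chelation. Iodinolysis with retention then gives the Z vinyl iodide.

Step 11
Reactants: 26 (Z)-3-iodo-2-methylprop-2-en-1-ol
Product: 28 (Z)-3-iodo-2-methylprop-2-enoic acid, via (Z)-3-iodo-2-methylprop-2-enal 27 (not isolated)
Conditions: TEMPO (10 mol %), PhI(OAc)2 (1.1 equiv), CH2Cl2, rt; then NaClO2, NaH2PO4, 2-methyl-2-butene, t-BuOH/H2O, 0 °C → rt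
Reagents that add atoms: sodium chlorite ([Na+].[O-]Cl=O)
Why: Oxoammonium oxidation of the allylic alcohol to the enal, then Pinnick oxidation to the acid. Neither reagent touches the vinyl iodide or the alkene geometry.

Step 12
Reactants: 28 (Z)-3-iodo-2-methylprop-2-enoic acid; 29 sodium methanethiolate
Product: 30 (Z)-2-methyl-3-(methylsulfanyl)prop-2-enoic acid
Conditions: NaSMe (2.5 equiv), CuI (10 mol %), degassed DMF, 60 °C; then 1 M HCl
Reagents that add atoms: sodium methanethiolate ([Na+].[S-]C)
Why: Copper-catalysed Ullmann-type C–S coupling of a vinyl iodide with a thiolate, assisted by the cis carboxylate, proceeds with retention of alkene geometry. Sulfur therefore stays cis to the carboxyl group.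

Step 13
Reactants: 21 (3S,4R,5R)-3,11-dihydroxyeremophila-6,9-dien-8-one; 30 (Z)-2-methyl-3-(methylsulfanyl)prop-2-enoic acid
Product: 31 (3R,4R,5R)-11-hydroxy-8-oxoeremophila-6,9-dien-3-yl (Z)-2-methyl-3-(methylsulfanyl)prop-2-enoate
Conditions: PPh3 (2 equiv), DIAD (2 equiv), 30 (2 equiv), PhMe, 0 °C → rt
Reagents that add atoms: none
Why: Mitsunobu esterification: the secondary C3 hydroxyl is activated as an alkoxyphosphonium ion and displaced by the carboxylate in an SN2 reaction, which inverts C3 to R and places the ester trans to the C4 methyl. The tertiary C11 alcohol is not activated, and the neutral conditions spare the vinyl sulfide and the dienone.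

Compound list

1 | 6-methoxy-3,4-dihydronaphthalen-2(1H)-one (6-methoxy-2-tetralone) | COc1ccc2CC(=O)CCc2c1 | starting material
2 | iodomethane | CI | starting material
3 | 1-(6-methoxy-3,4-dihydronaphthalen-2-yl)pyrrolidine | COc1ccc2C=C(N3CCCC3)CCc2c1 | intermediate
4 | 1-(6-methoxy-1-methyl-3,4-dihydronaphthalen-2(1H)-ylidene)pyrrolidin-1-ium iodide (racemic) | COc1ccc2C(C)C(=[N+]3CCCC3)CCc2c1.[I-] | intermediate
5 | rac-6-methoxy-1-methyl-3,4-dihydronaphthalen-2(1H)-one | COc1ccc2C(C)C(=O)CCc2c1 | intermediate
6 | (1R,2S)-6-methoxy-1-methyl-1,2,3,4-tetrahydronaphthalen-2-ol | O[C@H]1CCc2cc(OC)ccc2[C@H]1C | intermediate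
7 | (1R,2S)-6-methoxy-1-methyl-1,2,3,4,5,8-hexahydronaphthalen-2-ol | O[C@H]1CCC2=C([C@H]1C)CC=C(OC)C2 | intermediate
8 | ethane-1,2-diol | OCCO | starting material
9 | (3S,4R)-3-hydroxy-4-methyloctal-5(10)-en-8-one ethylene ketal | O[C@H]1CCC2=C([C@H]1C)CCC3(C2)OCCO3 | intermediate
10 | diiodomethane | ICI | starting material
11 | ethylzinc alkoxide of 9 | CC[Zn]O[C@H]1CCC2=C([C@H]1C)CCC3(C2)OCCO3 | intermediate
12 | (3S,4R,5S,10S)-3-hydroxy-4-methyl-5,10-methylenedecalin-8-one ethylene ketal | O[C@H]1CC[C@@]23C[C@@]2(CCC4(C3)OCCO4)[C@H]1C | intermediate
13 | (3S,4R,5S,10S)-3-hydroxy-4-methyl-5,10-methylenedecalin-8-one | O[C@H]1CC[C@@]23C[C@@]2(CCC(=O)C3)[C@H]1C | intermediate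
14 | (3S,4R,5R)-3-hydroxy-4,5-dimethyloctal-9-en-8-one | O[C@H]1CCC2=CC(=O)CC[C@]2(C)[C@H]1C | intermediate
15 | acetone | CC(C)=O | starting material
16 | dilithium C3-alkoxide C7,C8-dienolate of 14 | [Li]O[C@H]1CCC2=CC(O[Li])=CC[C@]2(C)[C@H]1C | intermediate
17 | (3S,4R,5R,7S)-3-hydroxy-7-(2-hydroxypropan-2-yl)-4,5-dimethyloctal-9-en-8-one | O[C@H]1CCC2=CC(=O)[C@H](C(C)(C)O)C[C@]2(C)[C@H]1C | intermediate
18 | (3S,4R,5R)-3-hydroxyeremophila-7(11),9-dien-8-one | O[C@H]1CCC2=CC(=O)C(=C(C)C)C[C@]2(C)[C@H]1C | intermediate
19 | dioxygen | O=O | starting material
20 | (3S,4R,5R)-11-hydroperoxy-3-hydroxyeremophila-6,9-dien-8-one | O[C@H]1CCC2=CC(=O)C(C(C)(C)OO)=C[C@]2(C)[C@H]1C | intermediate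
21 | (3S,4R,5R)-3,11-dihydroxyeremophila-6,9-dien-8-one | O[C@H]1CCC2=CC(=O)C(C(C)(C)O)=C[C@]2(C)[C@H]1C | intermediate
22 | prop-2-yn-1-ol | C#CCO | starting material
23 | methylmagnesium bromide | C[Mg]Br | starting material
24 | iodine | [I][I] | starting material
25 | (Z)-3-(bromomagnesio)-2-methylprop-2-en-1-ol bromomagnesium alkoxide | Br[Mg]/C=C(/C)CO[Mg]Br | intermediate
26 | (Z)-3-iodo-2-methylprop-2-en-1-ol | I/C=C(/C)CO | intermediate
27 | (Z)-3-iodo-2-methylprop-2-enal | I/C=C(/C)C=O | intermediate
28 | (Z)-3-iodo-2-methylprop-2-enoic acid | I/C=C(/C)C(=O)O | intermediate
29 | sodium methanethiolate | [Na+].[S-]C | starting material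
30 | (Z)-2-methyl-3-(methylsulfanyl)prop-2-enoic acid | CS/C=C(/C)C(=O)O | intermediate
31 | (3R,4R,5R)-11-hydroxy-8-oxoeremophila-6,9-dien-3-yl (Z)-2-methyl-3-(methylsulfanyl)prop-2-enoate | CS/C=C(/C)C(=O)O[C@@H]1CCC2=CC(=O)C(C(C)(C)O)=C[C@]2(C)[C@H]1C | target

Total step count: 13. Longest linear sequence: 10 steps (steps 1–9 and 13); the acid branch is 3 steps (10–12).

Least certain steps

Step 5 (key step). The most likely failure is slow methylene transfer to the tetrasubstituted alkene next to the C4 methyl. This would leave the reaction incomplete and let an undirected pathway erode the facial selectivity. O-methylation of the zinc alkoxide by excess carbenoid, or ketal opening by ZnI2, could follow on long reaction times. The fallback ties the carbene to the C3 oxygen so that it can reach only the required face. It sets out from 9, which is converted with glyoxylic acid chloride tosylhydrazone and PhNMe2, then Et3N, into the diazoacetate of 9, F1. Intramolecular cyclopropanation with Cu(acac)2 in hot toluene should give the cyclopropane-fused δ-lactone ketal F2. Aqueous HCl then removes the ketal and opens the C10–C14 bond, now pushed by the C8 enol and pulled by the lactone carbonyl, to the enone lactone F3. Saponification with LiOH gives the hydroxy acid F4, which is kept as its carboxylate because the free acid would relactonise. Hydrodecarboxylation of this salt under photoredox conditions (9-mesityl-10-methylacridinium perchlorate, PhSSPh, blue light) turns the C5 carboxymethyl group into the methyl and comes back to the route at 14. The price is four additional steps.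

Step 13. The axial C3 hydroxyl is flanked by the C4 methyl and is syn-axial to the C5 methyl. Activation may therefore be slow, and the alkoxyphosphonium ion may undergo E2 elimination towards C2 or C4 instead of substitution by the rather weakly acidic thioacrylic acid. The fallback separates inversion from acylation. It sets out from 21, which undergoes the Mitsunobu reaction with 4-nitrobenzoic acid (PPh3, DIAD) to give the inverted 4-nitrobenzoate F5. Methanolysis (K2CO3, MeOH) releases the inverted diol F6 with the equatorial C3 hydroxyl. Yamaguchi esterification of F6 with 30 (2,4,6-trichlorobenzoyl chloride, Et3N, then DMAP) proceeds with retention at C3 and comes back to the route at 31.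

Step 9. The ene reaction may abstract hydrogen from the C11 methyl groups instead of C6, which would put the hydroperoxide on C7 and leave an isopropenyl group. Overoxidation of the product dienone is a second possibility. The fallback avoids singlet oxygen and the dehydration. It sets out from 17, which already carries the C11 hydroxyl, and introduces C6=C7 by α′,β′-dehydrogenation with DDQ in dioxane at reflux, as in the conversion of 4-en-3-one steroids into 1,4-dien-3-ones. It comes back to the route at 21 and makes no compound outside the list (F0).

Step 2. The two flanks of a 2-tetralone carbonyl differ less than those of an aryl ketone, so enantiofacial discrimination may be incomplete. If reduction outruns epimerisation of C1, the cis selectivity suffers as well. The fallback gives up the dynamic resolution. It sets out from 5, which is reduced with LiBH(s-Bu)3 (THF, −78 °C), hydride entering anti to the methyl, to the racemic cis-tetralol F7. Kinetic resolution with Candida antarctica lipase B and vinyl acetate is expected, by the usual empirical rule for lipases, to acetylate the (1S,2R) enantiomer to the acetate F8 and leave the (1R,2S) alcohol. Separation comes back to the route at 6, at the cost of half of the material.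

Further compounds

F1 | step 5 | (3S,4R)-4-methyl-8-oxooctal-5(10)-en-3-yl diazoacetate 8-ethylene ketal | [N-]=[N+]=CC(=O)O[C@H]1CCC2=C([C@H]1C)CCC3(C2)OCCO3
F2 | step 5 | 5,10-cyclopropane-fused δ-lactone (C14 carbonyl joined to the C3 oxygen) of the 8-ethylene ketal | O5[C@H]1CC[C@@]23[C@@H](C5=O)[C@@]2(CCC4(C3)OCCO4)[C@H]1C
F3 | step 5 | (3S,4R,5S)-5-(carboxymethyl)-3-hydroxy-4-methyloctal-9-en-8-one 3,5-lactone | O1[C@H]2CCC3=CC(=O)CC[C@]3(CC1=O)[C@H]2C
F4 | step 5 | (3S,4R,5S)-5-(carboxymethyl)-3-hydroxy-4-methyloctal-9-en-8-one | O[C@H]1CCC2=CC(=O)CC[C@]2(CC(=O)O)[C@H]1C
F5 | step 13 | (3R,4R,5R)-11-hydroxy-8-oxoeremophila-6,9-dien-3-yl 4-nitrobenzoate | O=C(O[C@@H]1CCC2=CC(=O)C(C(C)(C)O)=C[C@]2(C)[C@H]1C)c1ccc(cc1)[N+](=O)[O-]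
F6 | step 13 | (3R,4R,5R)-3,11-dihydroxyeremophila-6,9-dien-8-one | O[C@@H]1CCC2=CC(=O)C(C(C)(C)O)=C[C@]2(C)[C@H]1C
F0 | step 9 | none | none
F7 | step 2 | rac-cis-6-methoxy-1-methyl-1,2,3,4-tetrahydronaphthalen-2-ol | O[C@H]1CCc2cc(OC)ccc2[C@H]1C.O[C@@H]1CCc2cc(OC)ccc2[C@@H]1C
F8 | step 2 | (1S,2R)-6-methoxy-1-methyl-1,2,3,4-tetrahydronaphthalen-2-yl acetate | CC(=O)O[C@@H]1CCc2cc(OC)ccc2[C@@H]1C
A1 | alternative 1 | (3R,4R,5R)-3-(tert-butyldimethylsilyloxy)-11-(triethylsilyloxy)eremophila-6,9-diene | CC(C)(C)[Si](C)(C)O[C@@H]1CCC2=CCC(C(C)(C)O[Si](CC)(CC)CC)=C[C@]2(C)[C@H]1C
A2 | alternative 2 | cis-fused 8-methoxy-4,5-dimethyloctal-8-en-3-one | O=C1CC[C@@H]2C=C(OC)CC[C@]2(C)[C@H]1C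
A3 | alternative 3 | trans-fused 3-(tert-butyldimethylsilyloxy)-11-(triethylsilyloxy)eremophil-6-en-10-ol | CC(C)(C)[Si](C)(C)O[C@@H]1CC[C@@]2(O)CCC(C(C)(C)O[Si](CC)(CC)CC)=C[C@]2(C)[C@H]1C
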